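**Analysis of the target**

Target 21 is a 7-oxabicyclo[4.1.0]hept-4-ene. Its cyclohexene ring is numbered here C1 (OMe), C2 (OBz), C3=C4, C5 and C6 (the epoxide carbons), and C7 is the benzoyloxymethyl carbon on C6. The four stereocentres are contiguous (1S,2R,5R,6R in this numbering). The methoxy group and the epoxide oxygen lie on one face, the C2 benzoate and the C7 arm on the other, and C6 is fully substituted. The vinyl epoxide (C3=C4–C5–O) is open to acid, halide and SN2' attack, and the two benzoates tolerate neither hydride nor enolate chemistry. Harsh acid or base also invites loss of methanol or benzoic acid towards an arene. The difficulty is to build a quaternary oxygenated carbon next to three oxygen-bearing stereocentres, to keep one methyl ether distinct from three other oxygens, and to bring in epoxide and esters late. The strategy rests on two features. The C5–C6 bond joins a carbon allylic to C3=C4 with a carbon that bears oxygen and the carboxyl-level C7, so C7–C6–C5–C4=C3 is the γ,δ-unsaturated acid left by an ester-enolate Claisen rearrangement whose ester oxygen sat on C3. And C1/C2, a trans methoxy/acyloxy pair, have the configuration of C3/C4 of D-glucose, so a 3-O-methyl sugar lactone with a two-carbon alkenyl unit on its C5 (lactone 12) holds every ring atom and two of the four stereocentres.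

**Retrosynthetic reasoning**

Atom mapping used below (carbohydrate numbering of 12 → target numbering): C1 → C7, C2 → C6, C3 → C1, C4 → C2, C5 → C3, C6 → C4, C7 → C5.

21 ⇒ 19 + 20. The two ester C–O bonds are cut first. Benzoates would not survive the enolate, hydride and desilylation steps, so they are put on last. The forward step is a double acylation of epoxy diol 19 with 20 under conditions that leave the vinyl epoxide closed.

19 ⇒ 17 (through 18). The epoxide is opened retrosynthetically at its C5–O bond, not at C6–O, because C6 is quaternary and cannot be an SN2 site. This turns the sensitive epoxide into a stored pair: a C6 silyl ether and a C5 chloride on opposite faces. Forward, desilylation must free the C6 oxygen, which closes on C5 with inversion. Chlorine is chosen because it can be installed with fixed alkene geometry in one carbon–carbon bond-forming step and needs no later activation.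

17 ⇒ 16 ⇒ 15. No skeletal bond is cut. C7 is taken back from alcohol to ester to acid, because the carboxylic acid is what the rearrangement delivers. Forward, methylation and hydride reduction must leave the allylic chloride and the two silyl ethers alone.

15 ⇒ 12 (through 14 and 13). This is the central disconnection: the C5–C6 bond is cut and the carboxyl oxygen is reconnected to C3. It is made here because C5 and C6 are the only two stereocentres the sugar does not supply, and because C5–C6 is the one bond that the carboxyl group can help to form intramolecularly. One step gains the carbocycle, the quaternary C6, the C5 stereocentre with its leaving group, and the C3=C4 alkene. The ring size does not change: the oxane oxygen is expelled into the carboxyl group and the two alkenyl carbons take its place, so the name "ring contraction" describes the heterocycle-to-carbocycle change only. Forward, the rearrangement has to set both new centres. The tether fixes the face at C6, and the E alkene fixes C5.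

12 ⇒ 11 ⇒ 9 (through 10). The lactone carbonyl is taken back to a lactol and then to an allyl glycoside. The allyl group protects the anomeric carbon through silylation, oxidation and olefination. It can be removed under neutral conditions that spare silyl ethers and the alkenyl chloride.

9 ⇒ 7 + 8. The alkene between sugar C6 and C7 is cut, so the one extra carbon and the chlorine both come from 8. The forward olefination must be E-selective, since the alkene geometry becomes the C5 configuration of the target.

7 ⇒ 6 ⇒ 5 ⇒ 3 + 4; 3 ⇒ 1 + 2. These are protecting-group and oxidation-level changes on the sugar. Exhaustive silylation of 3 with 4, selective release of the primary hydroxyl, and oxidation give 7. Glycoside 3 comes from the commercial sugar 1 and 2. The methyl ether and both stereocentres C1 and C2 of the target are present in 1 from the start.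

**Alternatives that were turned down**

Alternative 1: Two bonds, C1–C6 and C2–C3, are cut in a [4+2] sense.
- Forward step: pyrone A1 supplies C6, C5, C4 and C3 with C7 as its ester, and alkene A2 supplies C1 and C2. A chiral bis(oxazoline) complex of Cu(OSO2CF3)2 (divalent copper), chelated by the 1,3-dicarbonyl unit of A1, would drive an inverse-demand cycloaddition to the bridged lactone A3.
- For it: it is convergent, makes two C–C bonds and the quaternary C6 in one catalytic asymmetric step, and copies the trans C1/C2 relationship from the E alkene.
- Against it: both alkene carbons of A2 carry donor oxygens, so regiochemistry rests only on methoxy being the better donor than benzoyloxy, and A2 is not a shelf compound. In A3 the alkene sits at C4=C5 and the bridge oxygen on C3, whereas the target needs C3=C4 and oxygen on C5. The usual way on from such adducts is decarboxylative cycloreversion, which makes C6 trigonal. The C5/C6 epoxide would then have to be set by a later face-selective epoxidation with nothing to direct it to the methoxy face. The C2 benzoate would also have to survive reduction of the C7 ester.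
- Comparison: Alternative 1 is stronger on convergence and on steps to the ring. The chosen route offers instead that C5 and C6 are fixed by the rearrangement itself, with the leaving group for the epoxide already in place.

Alternative 2: The C1–C6 bond between the two carbinol carbons is cut.
- Forward step: SmI2 (divalent samarium) would couple the aldehyde and ketone of the (Z)-configured keto-aldehyde A4 to the cis-diol A5.
- For it: ketyl–carbonyl cyclisations of this kind reliably give cis diols, and the cis C1–O/C6–O relationship is what the target needs. On this one point it is at least as dependable as the chosen key step.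
- Against it: the ketone of A4 carries an α-alkoxy group at C5, and reductive cleavage of α-oxygenated ketones is among the fastest reactions of this reductant, so the C5 oxygen is at risk. Both carbonyls are β,γ-unsaturated and α-oxygenated, so A4 is prone to conjugation and epimerisation. After the ring is closed, the secondary C1 hydroxyl must be methylated next to a tertiary one, the C5 ether removed and activated, and two different silyl groups exchanged for benzoates.
- Comparison: the chosen route carries the methyl ether from the first compound, uses one kind of protecting group, and removes it in the same operation that closes the epoxide.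

Alternative 3: The C2–C3 bond is cut.
- Forward step: CrCl2 (divalent chromium) with catalytic NiCl2 would turn the (Z)-alkenyl iodide A6 into an alkenylchromium species that adds to its own aldehyde, giving allylic alcohol A7.
- For it: it has the shortest endgame, since A7 needs only one benzoylation. The coupling is selective for aldehydes and tolerates the ester.
- Against it: C1, C5 and C6 must all be built on the open chain of A6, as a trisubstituted epoxide with a cis-iodoalkenyl group and an epimerisable α-methoxy aldehyde. The vinyl epoxide is exposed to Lewis-acidic chromium chlorides. The C2 carbinol is created in the ring closure with only the C1 methoxy group to control it, and chelation and non-chelation models predict opposite faces.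
- Comparison: Alternative 3 wins on the number of steps after the key step. The chosen route takes C2 unchanged from the sugar and forms the vinyl epoxide only one step before the end.

Key step: step 8

**Remarks before the steps**

- Compounds 1–13 are named with carbohydrate numbering, compounds 14–21 with the target ring numbering defined above. The SMILES in the compound list are authoritative.
- Assumption: glycoside 3 is carried forward as the α-anomer, the expected major product. The β-anomer would serve equally, because the anomeric centre becomes the lactone carbonyl in step 7.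

**Route**

Step 1
Reactants: 1 3-O-methyl-D-glucose (pyranose, anomeric mixture); 2 allyl alcohol
Product: 3 allyl 3-O-methyl-α-D-glucopyranoside
Conditions: allyl alcohol (solvent), AcCl (cat., HCl in situ), 70 °C; then NaHCO3; α-anomer separated
Reagents that add atoms: allyl alcohol 2, C=CCO
Why: Fischer glycosidation under thermodynamic control should favour the axial (α) pyranoside through the anomeric effect; the allyl group can later be removed without acid.

Step 2
Reactants: 3 allyl 3-O-methyl-α-D-glucopyranoside; 4 tert-butyldimethylsilyl trifluoromethanesulfonate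
Product: 5 allyl 2,4,6-tri-O-(tert-butyldimethylsilyl)-3-O-methyl-α-D-glucopyranoside
Conditions: TBSOTf (4 equiv), 2,6-lutidine, CH2Cl2, 0 °C → rt
Reagents that add atoms: tert-butyldimethylsilyl trifluoromethanesulfonate 4, CC(C)(C)[Si](C)(C)OS(=O)(=O)C(F)(F)F
Why: Exhaustive O-silylation; the silyl triflate is reactive enough to cap the hindered O4 as well as O2 and O6.

Step 3
Reactants: 5 allyl 2,4,6-tri-O-(tert-butyldimethylsilyl)-3-O-methyl-α-D-glucopyranoside
Product: 6 allyl 2,4-di-O-(tert-butyldimethylsilyl)-3-O-methyl-α-D-glucopyranoside
Conditions: HF·pyridine, pyridine, THF, 0 °C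
Reagents that add atoms: none
Why: Selective desilylation; the primary silyl ether is the least hindered and should be cleaved first by buffered fluoride while the two secondary ethers stay.

Step 4
Reactants: 6 allyl 2,4-di-O-(tert-butyldimethylsilyl)-3-O-methyl-α-D-glucopyranoside
Product: 7 allyl 2,4-di-O-(tert-butyldimethylsilyl)-3-O-methyl-α-D-gluco-hexodialdo-1,5-pyranoside
Conditions: Dess–Martin periodinane, CH2Cl2, 0 °C → rt; used without storage
Reagents that add atoms: none
Why: Dess–Martin oxidation of the primary alcohol; the near-neutral medium should avoid β-elimination of the O4 silyloxy group and epimerisation at C5.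

Step 5
Reactants: 7 allyl 2,4-di-O-(tert-butyldimethylsilyl)-3-O-methyl-α-D-gluco-hexodialdo-1,5-pyranoside; 8 chloroform
Product: 9 allyl (E)-7-chloro-6,7-dideoxy-2,4-di-O-(tert-butyldimethylsilyl)-3-O-methyl-α-D-gluco-hept-6-enopyranoside
Conditions: CrCl2 (divalent chromium, 6 equiv), CHCl3 (2 equiv), THF, 65 °C
Reagents that add atoms: chloroform 8, ClC(Cl)Cl
Why: Takai chloro-olefination; the geminal dichromium species from 8 adds to the aldehyde and the anti elimination that follows should place chlorine trans to the sugar ring (E). The reagent is not basic, so C5 should keep its configuration.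

Step 6
Reactants: 9 allyl (E)-7-chloro-6,7-dideoxy-2,4-di-O-(tert-butyldimethylsilyl)-3-O-methyl-α-D-gluco-hept-6-enopyranoside
Product: 11 (E)-7-chloro-6,7-dideoxy-2,4-di-O-(tert-butyldimethylsilyl)-3-O-methyl-D-gluco-hept-6-enopyranose, via (E)-prop-1-enyl glycoside 10 (not isolated)
Conditions: [Ir(cod)(PMePh2)2]PF6 (cat., cod = cycloocta-1,5-diene; activated with H2, then degassed), THF, rt; then I2, NaHCO3, THF–H2O, rt
Reagents that add atoms: none
Why: Iridium-hydride isomerisation should move the allyl double bond next to oxygen, and iodine-assisted hydrolysis of that enol ether frees the hemiacetal at neutral pH. Hydrogen is removed before 9 is added, so neither alkene should be reduced.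

Step 7
Reactants: 11 (E)-7-chloro-6,7-dideoxy-2,4-di-O-(tert-butyldimethylsilyl)-3-O-methyl-D-gluco-hept-6-enopyranose
Product: 12 (E)-7-chloro-6,7-dideoxy-2,4-di-O-(tert-butyldimethylsilyl)-3-O-methyl-D-gluco-hept-6-enono-1,5-lactone
Conditions: Dess–Martin periodinane, CH2Cl2, rt
Reagents that add atoms: none
Why: Oxidation of a lactol to a lactone; O4 is silylated, so only the pyranose form exists and only the 1,5-lactone can result.

Step 8
Reactants: 12 (E)-7-chloro-6,7-dideoxy-2,4-di-O-(tert-butyldimethylsilyl)-3-O-methyl-D-gluco-hept-6-enono-1,5-lactone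
Product: 15 (1S,2R,5S,6R)-2,6-bis(tert-butyldimethylsilyloxy)-5-chloro-1-methoxycyclohex-3-ene-6-carboxylic acid, via silyl ketene acetal 13 (not isolated), via trimethylsilyl ester 14 (not isolated)
Conditions: Me3SiCl/Et3N (excess, present from the start), KN(SiMe3)2, THF, −78 °C; then toluene, 90 °C; aq. citric acid work-up
Reagents that add atoms: chlorotrimethylsilane, C[Si](C)(C)Cl (its Me3Si groups are carried by 13 and 14 only)
Why: KN(SiMe3)2 removes the hydrogen at sugar C2 of 12 while Me3SiCl is already present, so the potassium enolate should be O-silylated to the ring-fixed ketene acetal 13 before it can expel the C3 methoxy group (E1cB); on heating, 13 should undergo a concerted suprafacial [3,3] shift in which sugar C2 bonds to C7 while the C5–O5 bond breaks, giving silyl ester 14 and, after hydrolytic work-up, acid 15. The closest known reaction type is the Ireland–Claisen rearrangement of alkenyl lactone silyl ketene acetals to cycloalkene carboxylic acids; a chlorine on the accepting alkene carbon has not been tried in it. The cyclohexene is closed transannularly across positions 2 and 5 of the oxane, a pericyclic closure through a bicyclo[2.2.2]-like boat array rather than a polar exo or endo cyclisation, and the ring stays six-membered as O5 is exchanged for the two alkenyl carbons. A chair is excluded because the two reacting termini are tied together by the C3–C4 bridge, so only the boat is open. The new C6 centre (target numbering) is controlled by that tether: the bond can only form on the lactone face that carries the alkenyl group, which leaves the carboxyl cis to the C2 oxygen and trans to the methoxy group. The new C5 centre is controlled by the E geometry of the alkene: because the ring alkene C3=C4 must be cis, the E chlorine is delivered to the carboxyl face, anti to the C6 oxygen. The step needs silylation to outrun elimination, which the internal quench at −78 °C addresses, and needs diastereoselectivity at C5 and C6, which the ring and the alkene geometry fix without any reagent control.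

Step 9
Reactants: 15 (1S,2R,5S,6R)-2,6-bis(tert-butyldimethylsilyloxy)-5-chloro-1-methoxycyclohex-3-ene-6-carboxylic acid
Product: 16 methyl (1S,2R,5S,6R)-2,6-bis(tert-butyldimethylsilyloxy)-5-chloro-1-methoxycyclohex-3-ene-6-carboxylate
Conditions: Me3SiCHN2, toluene–MeOH, 0 °C → rt
Reagents that add atoms: (trimethylsilyl)diazomethane, C[Si](C)(C)C=[N+]=[N-]
Why: O-methylation of the carboxylate by the diazonium ion formed in situ; alkylation at oxygen is indifferent to the quaternary α-carbon and the neutral medium should leave the allylic chloride alone.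

Step 10
Reactants: 16 methyl (1S,2R,5S,6R)-2,6-bis(tert-butyldimethylsilyloxy)-5-chloro-1-methoxycyclohex-3-ene-6-carboxylate
Product: 17 [(1S,2R,5S,6S)-2,6-bis(tert-butyldimethylsilyloxy)-5-chloro-1-methoxycyclohex-3-en-6-yl]methanol
Conditions: i-Bu2AlH (3 equiv), CH2Cl2, −78 → −20 °C
Reagents that add atoms: none
Why: Ester reduction to the primary alcohol; at low temperature the aluminium hydride should not displace a hindered secondary chloride, and C6 has no hydrogen, so nothing can epimerise or eliminate.

Step 11
Reactants: 17 [(1S,2R,5S,6S)-2,6-bis(tert-butyldimethylsilyloxy)-5-chloro-1-methoxycyclohex-3-en-6-yl]methanol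
Product: 19 (1S,2R,5R,6R)-5,6-epoxy-6-(hydroxymethyl)-1-methoxycyclohex-3-en-2-ol, via chloro triol 18 (not isolated)
Conditions: n-Bu4NF (4 equiv), THF, 0 °C → rt
Reagents that add atoms: none
Why: Fluoride desilylation followed by intramolecular Williamson closure (3-exo-tet); the C6 alkoxide is trans to chlorine and displaces it with inversion at C5, which should put the epoxide on the methoxy face. The C7 oxygen is cis to chlorine and cannot reach the back of C5.

Step 12
Reactants: 19 (1S,2R,5R,6R)-5,6-epoxy-6-(hydroxymethyl)-1-methoxycyclohex-3-en-2-ol; 20 benzoyl chloride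
Product: 21 (1S,2R,5R,6R)-2-benzoyloxy-6-(benzoyloxymethyl)-5,6-epoxy-1-methoxycyclohex-3-ene, systematic name [(1R,2S,3R,6R)-3-(benzoyloxy)-2-methoxy-7-oxabicyclo[4.1.0]hept-4-en-1-yl]methyl benzoate
Conditions: BzCl (2.5 equiv), Et3N, DMAP (cat.), CH2Cl2, 0 °C
Reagents that add atoms: benzoyl chloride 20, O=C(Cl)c1ccccc1
Why: DMAP-catalysed acylation of the primary and the secondary allylic hydroxyl; no stereocentre is touched and the amine base keeps the medium non-acidic for the vinyl epoxide.

**Compound list**

1 | 3-O-methyl-D-glucose (pyranose form) | OC[C@H]1OC(O)[C@H](O)[C@@H](OC)[C@@H]1O | starting material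
2 | allyl alcohol | C=CCO | starting material
3 | allyl 3-O-methyl-α-D-glucopyranoside | OC[C@H]1O[C@H](OCC=C)[C@H](O)[C@@H](OC)[C@@H]1O | intermediate
4 | tert-butyldimethylsilyl trifluoromethanesulfonate | CC(C)(C)[Si](C)(C)OS(=O)(=O)C(F)(F)F | starting material
5 | allyl 2,4,6-tri-O-(tert-butyldimethylsilyl)-3-O-methyl-α-D-glucopyranoside | CC(C)(C)[Si](C)(C)OC[C@H]1O[C@H](OCC=C)[C@H](O[Si](C)(C)C(C)(C)C)[C@@H](OC)[C@@H]1O[Si](C)(C)C(C)(C)C | intermediate
6 | allyl 2,4-di-O-(tert-butyldimethylsilyl)-3-O-methyl-α-D-glucopyranoside | OC[C@H]1O[C@H](OCC=C)[C@H](O[Si](C)(C)C(C)(C)C)[C@@H](OC)[C@@H]1O[Si](C)(C)C(C)(C)C | intermediate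
7 | allyl 2,4-di-O-(tert-butyldimethylsilyl)-3-O-methyl-α-D-gluco-hexodialdo-1,5-pyranoside | O=C[C@H]1O[C@H](OCC=C)[C@H](O[Si](C)(C)C(C)(C)C)[C@@H](OC)[C@@H]1O[Si](C)(C)C(C)(C)C | intermediate
8 | chloroform | ClC(Cl)Cl | starting material
9 | allyl (E)-7-chloro-6,7-dideoxy-2,4-di-O-(tert-butyldimethylsilyl)-3-O-methyl-α-D-gluco-hept-6-enopyranoside | Cl/C=C/[C@H]1O[C@H](OCC=C)[C@H](O[Si](C)(C)C(C)(C)C)[C@@H](OC)[C@@H]1O[Si](C)(C)C(C)(C)C | intermediate
10 | (E)-prop-1-enyl glycoside corresponding to 9 | Cl/C=C/[C@H]1O[C@H](O/C=C/C)[C@H](O[Si](C)(C)C(C)(C)C)[C@@H](OC)[C@@H]1O[Si](C)(C)C(C)(C)C | intermediate (not isolated)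
11 | (E)-7-chloro-6,7-dideoxy-2,4-di-O-(tert-butyldimethylsilyl)-3-O-methyl-D-gluco-hept-6-enopyranose (lactol) | Cl/C=C/[C@H]1OC(O)[C@H](O[Si](C)(C)C(C)(C)C)[C@@H](OC)[C@@H]1O[Si](C)(C)C(C)(C)C | intermediate
12 | (E)-7-chloro-6,7-dideoxy-2,4-di-O-(tert-butyldimethylsilyl)-3-O-methyl-D-gluco-hept-6-enono-1,5-lactone | Cl/C=C/[C@H]1OC(=O)[C@H](O[Si](C)(C)C(C)(C)C)[C@@H](OC)[C@@H]1O[Si](C)(C)C(C)(C)C | intermediate (key-step precursor)
13 | cyclic silyl ketene acetal of 12: 6-[(E)-2-chloroethenyl]-3,5-bis(tert-butyldimethylsilyloxy)-4-methoxy-2-(trimethylsilyloxy)-5,6-dihydro-4H-pyran, ring C4–C6 configured as sugar C3–C5 of 12 | Cl/C=C/[C@H]1OC(O[Si](C)(C)C)=C(O[Si](C)(C)C(C)(C)C)[C@@H](OC)[C@@H]1O[Si](C)(C)C(C)(C)C | intermediate (not isolated)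
14 | trimethylsilyl ester of 15 | CO[C@H]1[C@H](O[Si](C)(C)C(C)(C)C)C=C[C@H](Cl)[C@]1(O[Si](C)(C)C(C)(C)C)C(=O)O[Si](C)(C)C | intermediate (not isolated)
15 | (1S,2R,5S,6R)-2,6-bis(tert-butyldimethylsilyloxy)-5-chloro-1-methoxycyclohex-3-ene-6-carboxylic acid | CO[C@H]1[C@H](O[Si](C)(C)C(C)(C)C)C=C[C@H](Cl)[C@]1(O[Si](C)(C)C(C)(C)C)C(=O)O | intermediate (key-step product)
16 | methyl (1S,2R,5S,6R)-2,6-bis(tert-butyldimethylsilyloxy)-5-chloro-1-methoxycyclohex-3-ene-6-carboxylate | CO[C@H]1[C@H](O[Si](C)(C)C(C)(C)C)C=C[C@H](Cl)[C@]1(O[Si](C)(C)C(C)(C)C)C(=O)OC | intermediate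
17 | [(1S,2R,5S,6S)-2,6-bis(tert-butyldimethylsilyloxy)-5-chloro-1-methoxycyclohex-3-en-6-yl]methanol | CO[C@H]1[C@H](O[Si](C)(C)C(C)(C)C)C=C[C@H](Cl)[C@]1(O[Si](C)(C)C(C)(C)C)CO | intermediate
18 | (1S,2R,5S,6S)-5-chloro-6-(hydroxymethyl)-1-methoxycyclohex-3-ene-2,6-diol | CO[C@H]1[C@H](O)C=C[C@H](Cl)[C@]1(O)CO | intermediate (not isolated)
19 | (1S,2R,5R,6R)-5,6-epoxy-6-(hydroxymethyl)-1-methoxycyclohex-3-en-2-ol | CO[C@H]1[C@H](O)C=C[C@H]2O[C@]21CO | intermediate
20 | benzoyl chloride | O=C(Cl)c1ccccc1 | starting material
21 | [(1R,2S,3R,6R)-3-(benzoyloxy)-2-methoxy-7-oxabicyclo[4.1.0]hept-4-en-1-yl]methyl benzoate | CO[C@H]1[C@H](OC(=O)c2ccccc2)C=C[C@H]2O[C@]21COC(=O)c1ccccc1 | target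

**Step count and least certain steps**

Total step count: 12. Longest linear sequence: 12 steps (1 → 21).

Step 8 (key step).
- What may go wrong: ketene acetal 13 must reach a boat in which the ring substituents turn axial-like, and the accepting alkene carbon bears chlorine, a combination without direct precedent. The shift may be so slow that other processes win: expulsion of the β-methoxy group if silylation of the enolate lags, or ionisation of the allylic chloride in 14 at the temperature the rearrangement needs.
- Fallback: this changes the terminus to boron, for which [3,3] shifts to α-substituted allylboronates are established, and makes the C5 leaving group afterwards. It sets out from aldehyde 7 and comes back at epoxy diol 19.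
  - Aldehyde 7 with 2-(dichloromethyl)-4,4,5,5-tetramethyl-1,3,2-dioxaborolane, CrCl2 (divalent chromium) and LiI in THF should give the (E)-alkenylboronate glycoside F1.
  - Deallylation and oxidation as in steps 6 and 7 should give lactol F2 and lactone F3.
  - The same silyl ketene acetal rearrangement should give boryl acid F4, with boron on the face that chlorine occupies in 15.
  - NaBO3·4H2O in THF–H2O should oxidise the C–B bond with retention to hydroxy acid F5.
  - Me3SiCHN2 should give hydroxy ester F6, and MsCl/Et3N the mesylate F7.
  - i-Bu2AlH should give the primary alcohol F8, and n-Bu4NF should then remove both silyl groups and close the epoxide to 19.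

Step 5.
- What may go wrong: the aldehyde is hindered and carries a β-silyloxy group, so incomplete conversion, β-elimination under the Lewis-acidic trivalent chromium formed, or erosion of E selectivity are possible. Any Z alkene would end as the C5 epimer, which cannot close to the epoxide.
- Fallback: this sets out from 7 and comes back at 9. Seyferth–Gilbert homologation with dimethyl (1-diazo-2-oxopropyl)phosphonate and K2CO3 in MeOH should give the terminal alkyne F9. Hydrozirconation with one equivalent of Cp2Zr(H)Cl in THF adds syn, and the alkyne should react faster than the allyl alkene. N-Chlorosuccinimide should then replace zirconium with retention, so the E geometry is set by mechanism.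

Step 11.
- What may go wrong: cleavage of the tertiary silyl ether at C6 may stall beside the free neopentyl alcohol, with silyl migration between O6 and O7. While the allylic chloride waits for its alkoxide, substitution by fluoride could compete with ring closure.
- Fallback: this sets out from ester 16 and comes back at 19, and also bypasses step 10. n-Bu4NF on 16 should unveil the more acidic α-hydroxy ester, whose alkoxide closes to the glycidic ester F10 with no primary alcohol nearby. NaBH4 in MeOH at 0 °C should then reduce the activated ester to 19.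

Step 3.
- What may go wrong: cleavage may not stop at the primary position, or the O4 silyl group may migrate to O6 once the primary hydroxyl is free.
- Fallback: this sets out from 3 and comes back at 6, and differentiates O6 by acylation instead. Pivaloyl chloride in pyridine at −20 °C should acylate only the primary hydroxyl to give F11. TBSOTf/2,6-lutidine should give F12, and i-Bu2AlH at −78 °C should remove the pivaloate to give 6.

**Further compounds**

F1 | step 8 | allyl (E)-6,7-dideoxy-7-(4,4,5,5-tetramethyl-1,3,2-dioxaborolan-2-yl)-2,4-di-O-(tert-butyldimethylsilyl)-3-O-methyl-α-D-gluco-hept-6-enopyranoside | CC1(C)OB(/C=C/[C@H]2O[C@H](OCC=C)[C@H](O[Si](C)(C)C(C)(C)C)[C@@H](OC)[C@@H]2O[Si](C)(C)C(C)(C)C)OC1(C)C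
F2 | step 8 | lactol corresponding to F1 (free anomeric hydroxyl) | CC1(C)OB(/C=C/[C@H]2OC(O)[C@H](O[Si](C)(C)C(C)(C)C)[C@@H](OC)[C@@H]2O[Si](C)(C)C(C)(C)C)OC1(C)C
F3 | step 8 | 1,5-lactone corresponding to F2 (boron analogue of 12) | CC1(C)OB(/C=C/[C@H]2OC(=O)[C@H](O[Si](C)(C)C(C)(C)C)[C@@H](OC)[C@@H]2O[Si](C)(C)C(C)(C)C)OC1(C)C
F4 | step 8 | 2,6-bis(tert-butyldimethylsilyloxy)-1-methoxy-5-(4,4,5,5-tetramethyl-1,3,2-dioxaborolan-2-yl)cyclohex-3-ene-6-carboxylic acid, configured as 15 with boron in place of chlorine | CO[C@H]1[C@H](O[Si](C)(C)C(C)(C)C)C=C[C@H](B2OC(C)(C)C(C)(C)O2)[C@]1(O[Si](C)(C)C(C)(C)C)C(=O)O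
F5 | step 8 | 2,6-bis(tert-butyldimethylsilyloxy)-5-hydroxy-1-methoxycyclohex-3-ene-6-carboxylic acid, C5 hydroxyl on the carboxyl face | CO[C@H]1[C@H](O[Si](C)(C)C(C)(C)C)C=C[C@H](O)[C@]1(O[Si](C)(C)C(C)(C)C)C(=O)O
F6 | step 8 | methyl ester of F5 | CO[C@H]1[C@H](O[Si](C)(C)C(C)(C)C)C=C[C@H](O)[C@]1(O[Si](C)(C)C(C)(C)C)C(=O)OC
F7 | step 8 | 5-O-methanesulfonate of F6 | CO[C@H]1[C@H](O[Si](C)(C)C(C)(C)C)C=C[C@H](OS(C)(=O)=O)[C@]1(O[Si](C)(C)C(C)(C)C)C(=O)OC
F8 | step 8 | primary alcohol from F7 (methanesulfonate analogue of 17) | CO[C@H]1[C@H](O[Si](C)(C)C(C)(C)C)C=C[C@H](OS(C)(=O)=O)[C@]1(O[Si](C)(C)C(C)(C)C)CO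
F9 | step 5 | allyl 6,7-dideoxy-2,4-di-O-(tert-butyldimethylsilyl)-3-O-methyl-α-D-gluco-hept-6-ynopyranoside | C#C[C@H]1O[C@H](OCC=C)[C@H](O[Si](C)(C)C(C)(C)C)[C@@H](OC)[C@@H]1O[Si](C)(C)C(C)(C)C
F10 | step 11 | methyl 5,6-epoxy-2-hydroxy-1-methoxycyclohex-3-ene-6-carboxylate, configured as 19 | CO[C@H]1[C@H](O)C=C[C@H]2O[C@]21C(=O)OC
F11 | step 3 | allyl 3-O-methyl-6-O-pivaloyl-α-D-glucopyranoside | CC(C)(C)C(=O)OC[C@H]1O[C@H](OCC=C)[C@H](O)[C@@H](OC)[C@@H]1O
F12 | step 3 | allyl 2,4-di-O-(tert-butyldimethylsilyl)-3-O-methyl-6-O-pivaloyl-α-D-glucopyranoside | CC(C)(C)C(=O)OC[C@H]1O[C@H](OCC=C)[C@H](O[Si](C)(C)C(C)(C)C)[C@@H](OC)[C@@H]1O[Si](C)(C)C(C)(C)C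
A1 | alternative 1 | methyl 2-oxo-2H-pyran-3-carboxylate | COC(=O)C1=CC=COC1=O
A2 | alternative 1 | (E)-2-methoxyethenyl benzoate | CO/C=C/OC(=O)c1ccccc1
A3 | alternative 1 | methyl 7-(benzoyloxy)-8-methoxy-3-oxo-2-oxabicyclo[2.2.2]oct-5-ene-4-carboxylate | CO[C@H]1[C@H](OC(=O)c3ccccc3)[C@@H]2C=C[C@@]1(C(=O)OC)C(=O)O2
A4 | alternative 2 | (2R,3Z,5S)-2-(tert-butyldimethylsilyloxy)-7-(tert-butyldiphenylsilyloxy)-5-[(4-methoxybenzyl)oxy]-6-oxohept-3-enal | O=C[C@H](O[Si](C)(C)C(C)(C)C)/C=C\[C@H](OCc1ccc(OC)cc1)C(=O)CO[Si](c1ccccc1)(c1ccccc1)C(C)(C)C
A5 | alternative 2 | 2-(tert-butyldimethylsilyloxy)-6-[(tert-butyldiphenylsilyloxy)methyl]-5-[(4-methoxybenzyl)oxy]cyclohex-3-ene-1,6-diol, C1 and C6 hydroxyls cis (target ring numbering) | O[C@H]1[C@H](O[Si](C)(C)C(C)(C)C)C=C[C@H](OCc2ccc(OC)cc2)[C@]1(O)CO[Si](c3ccccc3)(c4ccccc4)C(C)(C)C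
A6 | alternative 3 | {3-[(Z)-2-iodoethenyl]-2-(1-methoxy-2-oxoethyl)oxiran-2-yl}methyl benzoate, configured as C1, C5 and C6 of the target | I/C=C\[C@H]1O[C@@]1(COC(=O)c2ccccc2)[C@@H](OC)C=O
A7 | alternative 3 | [(1R,2S,3R,6R)-3-hydroxy-2-methoxy-7-oxabicyclo[4.1.0]hept-4-en-1-yl]methyl benzoate | CO[C@H]1[C@H](O)C=C[C@H]2O[C@]21COC(=O)c1ccccc1
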